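**Assumption:** the given SMILES has no stereocentre and no configurationally defined axis, so the target is achiral as drawn and no enantiocontrol is needed. The transient stereocentres in 7 and 23 are racemic and are destroyed later. Compounds 1, 3, 10 and 14 are taken as catalogue chemicals.

## Retrosynthetic overview

1. The target comes from its penta-MOM ether by one final acetal cleavage; all four benzene rings (A, B, C, D) are bought intact.
2. The five-membered indenone ring is formed last, by a proposed (4+1) annulation: a ring C/D 2-aroylbenzaldehyde supplies C1, C7a, C3a and C3, and a ring A/B aryldiazomethane supplies C2.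
3. The ring C/D keto-aldehyde comes from lithiated orcinol bis-MOM ether plus 2-bromo-4-methoxy-6-(methoxymethoxy)benzaldehyde, then oxidation and formylation of the C–Br bond.
4. The ring A/B aldehyde comes from a carboxylate-assisted Ullmann diaryl ether synthesis between a ring A 2-bromobenzoic acid and a ring B salicylaldehyde.
5. Regiochemistry of the indenone is fixed by which carbon of ring C carries the aldehyde and which the ketone.

## Route

**Step 1**
Reactants: 1 orcinol (5-methylbenzene-1,3-diol)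
Product: 2 1,3-bis(methoxymethoxy)-5-methylbenzene
Conditions: MOMCl (2.5 equiv), iPr2NEt, CH2Cl2, 0 °C to rt
Reagents that add atoms: chloromethyl methyl ether (MOMCl), COCCl
Why: Williamson-type O-alkylation of both phenols gives the bis-MOM ether, whose two acetal oxygens later direct lithiation to the carbon between them.

**Step 2**
Reactants: 3 2-bromo-4,6-dimethoxybenzaldehyde
Product: 4 2-bromo-6-hydroxy-4-methoxybenzaldehyde
Conditions: BCl3 (1.2 equiv), CH2Cl2, −78 to 0 °C; then H2O
Reagents that add atoms: none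
Why: Chelation-controlled Lewis-acid ether cleavage removes only the methyl ether ortho to the aldehyde, because only that oxygen forms a six-membered boron chelate with the carbonyl.

**Step 3**
Reactants: 4 2-bromo-6-hydroxy-4-methoxybenzaldehyde
Product: 5 2-bromo-4-methoxy-6-(methoxymethoxy)benzaldehyde
Conditions: MOMCl (1.5 equiv), iPr2NEt, CH2Cl2, 0 °C to rt
Reagents that add atoms: chloromethyl methyl ether (MOMCl), COCCl
Why: MOM protection (O-alkylation) of the single phenol proceeds under mild base that leaves the aldehyde and aryl bromide untouched.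

**Step 4**
Reactants: 2 1,3-bis(methoxymethoxy)-5-methylbenzene; 5 2-bromo-4-methoxy-6-(methoxymethoxy)benzaldehyde
Product: 7 rac-[2-bromo-4-methoxy-6-(methoxymethoxy)phenyl][2,6-bis(methoxymethoxy)-4-methylphenyl]methanol, via aryllithium 6 (not isolated)
Conditions: 2 (1.15 equiv), n-BuLi (1.1 equiv), THF, 0 °C, 1 h; then 5, −78 to 0 °C; aq. NH4Cl
Reagents that add atoms: none
Why: Directed ortho-lithiation between the two MOM ethers followed by 1,2-addition to the aldehyde, which is much faster than Br/Li exchange at −78 °C; the new carbinol centre is racemic and is removed in step 5.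

**Step 5**
Reactants: 7 rac-[2-bromo-4-methoxy-6-(methoxymethoxy)phenyl][2,6-bis(methoxymethoxy)-4-methylphenyl]methanol
Product: 8 [2-bromo-4-methoxy-6-(methoxymethoxy)phenyl][2,6-bis(methoxymethoxy)-4-methylphenyl]methanone
Conditions: Dess–Martin periodinane (1.3 equiv), CH2Cl2, 0 °C to rt
Reagents that add atoms: none
Why: Dess–Martin oxidation of a doubly benzylic secondary alcohol is fast and compatible with MOM ethers and the aryl bromide.

**Step 6**
Reactants: 8 [2-bromo-4-methoxy-6-(methoxymethoxy)phenyl][2,6-bis(methoxymethoxy)-4-methylphenyl]methanone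
Product: 9 2-[2,6-bis(methoxymethoxy)-4-methylbenzoyl]-5-methoxy-3-(methoxymethoxy)benzaldehyde
Conditions: Pd(OAc)2 (3 mol %), di(1-adamantyl)-n-butylphosphine (9 mol %), CO/H2 (1:1, 5 bar), TMEDA, toluene, 100 °C
Reagents that add atoms: carbon monoxide, [C-]#[O+]
Why: Palladium-catalysed reductive carbonylation (formylation) of the aryl bromide: oxidative addition to zerovalent palladium, CO insertion and hydrogenolysis of the acyl complex, with the non-enolisable diaryl ketone as a spectator.

**Step 7**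
Reactants: 10 3-bromo-5-methylphenol
Product: 11 1-bromo-3-(methoxymethoxy)-5-methylbenzene
Conditions: MOMCl (1.3 equiv), iPr2NEt, CH2Cl2, 0 °C to rt
Reagents that add atoms: chloromethyl methyl ether (MOMCl), COCCl
Why: MOM protection (O-alkylation) installs the directing and protecting group needed for the next lithiation.

**Step 8**
Reactants: 11 1-bromo-3-(methoxymethoxy)-5-methylbenzene
Product: 13 2-bromo-6-(methoxymethoxy)-4-methylbenzoic acid, via aryllithium 12 (not isolated)
Conditions: LiN(iPr)2 (1.1 equiv), THF, −78 °C, 45 min; CO2 (g), −78 °C to rt; aq. HCl to pH 3, 0 °C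
Reagents that add atoms: carbon dioxide, O=C=O
Why: Directed ortho-metalation by the amide base removes the most acidic proton, flanked by Br and OMOM, and carboxylation at −78 °C traps the aryllithium before LiBr loss to an aryne.

**Step 9**
Reactants: 14 2-hydroxy-5-methoxybenzaldehyde
Product: 15 3-bromo-2-hydroxy-5-methoxybenzaldehyde
Conditions: Br2 (1.05 equiv), NaOAc, AcOH, rt
Reagents that add atoms: bromine, BrBr
Why: Electrophilic aromatic bromination goes ortho to the phenol because the para position is blocked by the methoxy group.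

**Step 10**
Reactants: 15 3-bromo-2-hydroxy-5-methoxybenzaldehyde
Product: 16 2,3-dihydroxy-5-methoxybenzaldehyde
Conditions: NaOH (2 M aq), Cu powder (10 mol %), reflux, N2; then aq. HCl
Reagents that add atoms: sodium hydroxide, [Na+].[OH-]
Why: Copper-mediated Ullmann-type hydroxylation of an ortho-bromophenoxide, the classical conversion of bromo-hydroxybenzaldehydes into catechol aldehydes; the phenoxide protects the aldehyde from Cannizzaro reaction.

**Step 11**
Reactants: 16 2,3-dihydroxy-5-methoxybenzaldehyde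
Product: 17 2-hydroxy-5-methoxy-3-(methoxymethoxy)benzaldehyde
Conditions: NaH (2.1 equiv), DMF, 0 °C; then MOMCl (1.0 equiv), 0 °C to rt; aq. NH4Cl
Reagents that add atoms: chloromethyl methyl ether (MOMCl), COCCl
Why: Regioselective O-alkylation of the dianion: the 3-oxide, not chelated to the aldehyde, is the more nucleophilic oxygen and takes the single equivalent of MOMCl.

**Step 12**
Reactants: 17 2-hydroxy-5-methoxy-3-(methoxymethoxy)benzaldehyde; 13 2-bromo-6-(methoxymethoxy)-4-methylbenzoic acid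
Product: 18 2-[2-formyl-4-methoxy-6-(methoxymethoxy)phenoxy]-6-(methoxymethoxy)-4-methylbenzoic acid
Conditions: CuI (10 mol %), Cu powder (10 mol %), K2CO3, pyridine (0.2 equiv), DMF, 120 °C; then aq. citric acid
Reagents that add atoms: none
Why: Ullmann diaryl ether condensation, in which the ortho-carboxylate of 13 binds copper and accelerates substitution of the adjacent bromide even by a hindered phenoxide.

**Step 13**
Reactants: 18 2-[2-formyl-4-methoxy-6-(methoxymethoxy)phenoxy]-6-(methoxymethoxy)-4-methylbenzoic acid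
Product: 19 methyl 2-[2-formyl-4-methoxy-6-(methoxymethoxy)phenoxy]-6-(methoxymethoxy)-4-methylbenzoate
Conditions: MeI (1.5 equiv), K2CO3, DMF, rt
Reagents that add atoms: iodomethane, CI
Why: SN2 alkylation of the carboxylate esterifies the hindered 2,6-disubstituted acid without needing attack at its carbonyl.

**Step 14**
Reactants: 19 methyl 2-[2-formyl-4-methoxy-6-(methoxymethoxy)phenoxy]-6-(methoxymethoxy)-4-methylbenzoate
Product: 20 methyl 2-[4-methoxy-2-(methoxymethoxy)-6-{(E)-[2-(4-methylbenzenesulfonyl)hydrazinylidene]methyl}phenoxy]-6-(methoxymethoxy)-4-methylbenzoate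
Conditions: TsNHNH2 (1.05 equiv), MeOH, rt
Reagents that add atoms: 4-methylbenzenesulfonohydrazide (TsNHNH2), Cc1ccc(cc1)S(=O)(=O)NN
Why: Hydrazone condensation of the aldehyde is selective over the hindered ester and gives the crystalline E-tosylhydrazone.

**Step 15**
Reactants: 9 2-[2,6-bis(methoxymethoxy)-4-methylbenzoyl]-5-methoxy-3-(methoxymethoxy)benzaldehyde; 20 methyl 2-[4-methoxy-2-(methoxymethoxy)-6-{(E)-[2-(4-methylbenzenesulfonyl)hydrazinylidene]methyl}phenoxy]-6-(methoxymethoxy)-4-methylbenzoate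
Product: 24 methyl 2-{2-[3-[2,6-bis(methoxymethoxy)-4-methylphenyl]-6-methoxy-4-(methoxymethoxy)-1-oxo-1H-inden-2-yl]-4-methoxy-6-(methoxymethoxy)phenoxy}-6-(methoxymethoxy)-4-methylbenzoate, via aryldiazomethane 21 (not isolated), via 1,4-diketone 22 (not isolated), via aldol adduct 23 (not isolated)
Conditions: 9 (1.0 equiv), Cs2CO3 (3 equiv), 1,4-dioxane, 100 °C; 20 (1.3 equiv) added over 4 h
Reagents that add atoms: none
Why: Proposed new method: a base-mediated (4+1) indenone annulation of a 2-aroylbenzaldehyde with an aryldiazomethane, in which Cs2CO3 converts 20 into diazo compound 21 (Bamford–Stevens), its nucleophilic carbon adds to the only aldehyde of 9 (the tetra-ortho-substituted ketone is too hindered), the betaine loses N2 with 1,2-hydride shift to give benzyl ketone 22, and the same base enolises the doubly activated CH2 (pKa about 18) for a 5-exo-trig aldol onto the neighbouring ketone (23) and E1cB dehydration to the conjugated indenone, so that C1–C2 and C2=C3 are formed with regiochemistry fixed by the aldehyde and ketone positions; the closest known reaction types are the metal-free coupling of N-tosylhydrazones with aldehydes to give ketones and the classical aldol cyclodehydration of 2-acylbenzophenones, which have not been merged into an indenone synthesis; no stereocentre survives.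

**Step 16**
Reactants: 24 methyl 2-{2-[3-[2,6-bis(methoxymethoxy)-4-methylphenyl]-6-methoxy-4-(methoxymethoxy)-1-oxo-1H-inden-2-yl]-4-methoxy-6-(methoxymethoxy)phenoxy}-6-(methoxymethoxy)-4-methylbenzoate
Product: 25 ascomindone B
Conditions: HCl (3 M in MeOH), MeOH/THF, 45 °C
Reagents that add atoms: none
Why: Acid-catalysed acetal cleavage removes all five MOM groups while the aryl methyl ethers, the indenone and the methyl ester (degenerate in methanol) are stable; the same acid would also cyclodehydrate any residual 22 or 23.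

## Compound list

1 | orcinol (5-methylbenzene-1,3-diol) | Cc1cc(O)cc(O)c1 | starting material
2 | 1,3-bis(methoxymethoxy)-5-methylbenzene | Cc1cc(OCOC)cc(OCOC)c1 | intermediate
3 | 2-bromo-4,6-dimethoxybenzaldehyde | COc1cc(Br)c(C=O)c(OC)c1 | starting material
4 | 2-bromo-6-hydroxy-4-methoxybenzaldehyde | COc1cc(O)c(C=O)c(Br)c1 | intermediate
5 | 2-bromo-4-methoxy-6-(methoxymethoxy)benzaldehyde | COCOc1cc(OC)cc(Br)c1C=O | intermediate
6 | [2,6-bis(methoxymethoxy)-4-methylphenyl]lithium (not isolated) | [Li]c1c(OCOC)cc(C)cc1OCOC | intermediate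
7 | rac-[2-bromo-4-methoxy-6-(methoxymethoxy)phenyl][2,6-bis(methoxymethoxy)-4-methylphenyl]methanol (racemate) | COCOc1cc(OC)cc(Br)c1C(O)c1c(OCOC)cc(C)cc1OCOC | intermediate
8 | [2-bromo-4-methoxy-6-(methoxymethoxy)phenyl][2,6-bis(methoxymethoxy)-4-methylphenyl]methanone | COCOc1cc(OC)cc(Br)c1C(=O)c1c(OCOC)cc(C)cc1OCOC | intermediate
9 | 2-[2,6-bis(methoxymethoxy)-4-methylbenzoyl]-5-methoxy-3-(methoxymethoxy)benzaldehyde | COCOc1cc(OC)cc(C=O)c1C(=O)c1c(OCOC)cc(C)cc1OCOC | intermediate
10 | 3-bromo-5-methylphenol | Cc1cc(O)cc(Br)c1 | starting material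
11 | 1-bromo-3-(methoxymethoxy)-5-methylbenzene | Cc1cc(Br)cc(OCOC)c1 | intermediate
12 | [2-bromo-6-(methoxymethoxy)-4-methylphenyl]lithium (not isolated) | [Li]c1c(Br)cc(C)cc1OCOC | intermediate
13 | 2-bromo-6-(methoxymethoxy)-4-methylbenzoic acid | Cc1cc(Br)c(C(=O)O)c(OCOC)c1 | intermediate
14 | 2-hydroxy-5-methoxybenzaldehyde | COc1ccc(O)c(C=O)c1 | starting material
15 | 3-bromo-2-hydroxy-5-methoxybenzaldehyde | COc1cc(Br)c(O)c(C=O)c1 | intermediate
16 | 2,3-dihydroxy-5-methoxybenzaldehyde | COc1cc(O)c(O)c(C=O)c1 | intermediate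
17 | 2-hydroxy-5-methoxy-3-(methoxymethoxy)benzaldehyde | COCOc1cc(OC)cc(C=O)c1O | intermediate
18 | 2-[2-formyl-4-methoxy-6-(methoxymethoxy)phenoxy]-6-(methoxymethoxy)-4-methylbenzoic acid | COCOc1cc(C)cc(Oc2c(OCOC)cc(OC)cc2C=O)c1C(=O)O | intermediate
19 | methyl 2-[2-formyl-4-methoxy-6-(methoxymethoxy)phenoxy]-6-(methoxymethoxy)-4-methylbenzoate | COCOc1cc(C)cc(Oc2c(OCOC)cc(OC)cc2C=O)c1C(=O)OC | intermediate
20 | methyl 2-[4-methoxy-2-(methoxymethoxy)-6-{(E)-[2-(4-methylbenzenesulfonyl)hydrazinylidene]methyl}phenoxy]-6-(methoxymethoxy)-4-methylbenzoate | COCOc1cc(C)cc(Oc2c(OCOC)cc(OC)cc2/C=N/NS(=O)(=O)c2ccc(C)cc2)c1C(=O)OC | intermediate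
21 | methyl 2-[2-(diazomethyl)-4-methoxy-6-(methoxymethoxy)phenoxy]-6-(methoxymethoxy)-4-methylbenzoate (not isolated) | COCOc1cc(C)cc(Oc2c(OCOC)cc(OC)cc2C=[N+]=[N-])c1C(=O)OC | intermediate
22 | methyl 2-[2-(2-{2-[2,6-bis(methoxymethoxy)-4-methylbenzoyl]-5-methoxy-3-(methoxymethoxy)phenyl}-2-oxoethyl)-4-methoxy-6-(methoxymethoxy)phenoxy]-6-(methoxymethoxy)-4-methylbenzoate (not isolated) | COCOc1cc(C)cc(Oc2c(OCOC)cc(OC)cc2CC(=O)c2cc(OC)cc(OCOC)c2C(=O)c2c(OCOC)cc(C)cc2OCOC)c1C(=O)OC | intermediate
23 | methyl 2-{2-[3-[2,6-bis(methoxymethoxy)-4-methylphenyl]-3-hydroxy-6-methoxy-4-(methoxymethoxy)-1-oxo-2,3-dihydro-1H-inden-2-yl]-4-methoxy-6-(methoxymethoxy)phenoxy}-6-(methoxymethoxy)-4-methylbenzoate (racemic diastereomer mixture; not isolated) | COCOc1cc(C)cc(Oc2c(OCOC)cc(OC)cc2C2C(=O)c3cc(OC)cc(OCOC)c3C2(O)c2c(OCOC)cc(C)cc2OCOC)c1C(=O)OC | intermediate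
24 | methyl 2-{2-[3-[2,6-bis(methoxymethoxy)-4-methylphenyl]-6-methoxy-4-(methoxymethoxy)-1-oxo-1H-inden-2-yl]-4-methoxy-6-(methoxymethoxy)phenoxy}-6-(methoxymethoxy)-4-methylbenzoate | COCOc1cc(C)cc(Oc2c(OCOC)cc(OC)cc2C2=C(c3c(OCOC)cc(C)cc3OCOC)c3c(OCOC)cc(OC)cc3C2=O)c1C(=O)OC | intermediate
25 | ascomindone B: methyl 2-{2-[3-(2,6-dihydroxy-4-methylphenyl)-4-hydroxy-6-methoxy-1-oxo-1H-inden-2-yl]-6-hydroxy-4-methoxyphenoxy}-6-hydroxy-4-methylbenzoate (achiral) | COC(=O)c1c(O)cc(C)cc1Oc1c(O)cc(OC)cc1C1=C(c2c(O)cc(C)cc2O)c2c(O)cc(OC)cc2C1=O | target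

## Step count and risk

Total steps: 16. Longest linear sequence: 8 steps (14 to 25, steps 9 to 16).

**Three steps most likely to fail**

**Step 15 (proposed new annulation).** Risks are carbene-type decomposition of 21 before it meets the aldehyde and a slow aldol onto the very hindered ketone.
Fallback with known chemistry, setting out from 19 and 9 and returning at 24: 19 is reduced (NaBH4, MeOH, 0 °C) to methyl 2-[2-(hydroxymethyl)-4-methoxy-6-(methoxymethoxy)phenoxy]-6-(methoxymethoxy)-4-methylbenzoate F1. Appel bromination (CBr4, PPh3, CH2Cl2) gives methyl 2-[2-(bromomethyl)-4-methoxy-6-(methoxymethoxy)phenoxy]-6-(methoxymethoxy)-4-methylbenzoate F2. Zinc insertion (Zn dust, LiCl, THF, rt) gives the ester-tolerant benzylic zinc reagent bromo{[3-methoxy-2-[2-(methoxycarbonyl)-3-(methoxymethoxy)-5-methylphenoxy]-5-(methoxymethoxy)phenyl]methyl}zinc F3. This adds to the aldehyde of 9 (THF, 0 °C to rt) to give methyl 2-[2-(2-{2-[2,6-bis(methoxymethoxy)-4-methylbenzoyl]-5-methoxy-3-(methoxymethoxy)phenyl}-2-hydroxyethyl)-4-methoxy-6-(methoxymethoxy)phenoxy]-6-(methoxymethoxy)-4-methylbenzoate F4, in equilibrium with its lactol. Dess–Martin oxidation of F4 gives diketone 22, and the classical aldol cyclodehydration (KOH, MeOH, 50 °C) closes it to 24.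

**Step 12 (intermolecular Ullmann ether synthesis).** The phenol of 17 is di-ortho-substituted and hydrogen-bonded to the aldehyde, so it is a poor nucleophile.
Fallback, setting out from 16 and 13 and returning at 19, makes the C–O bond intramolecularly through a depsidone. Acid 13 is esterified with the more nucleophilic 3-OH of 16 (EDC·HCl, DMAP, CH2Cl2) to give 3-formyl-2-hydroxy-5-methoxyphenyl 2-bromo-6-(methoxymethoxy)-4-methylbenzoate F5. Intramolecular Ullmann etherification (CuI, Cs2CO3, pyridine, 110 °C) closes the seven-membered lactone, the depsidone in which the ring B phenolic oxygen is joined to the former C–Br carbon of ring A, F6. Methanolysis (NaOMe, MeOH, rt) opens the lactone to methyl 2-(2-formyl-6-hydroxy-4-methoxyphenoxy)-6-(methoxymethoxy)-4-methylbenzoate F7. MOMCl/iPr2NEt then gives 19, so step 13 is no longer needed.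

**Step 6 (formylation next to a bulky aroyl group).** Risks are hydrodebromination and slow CO insertion.
Fallback, setting out from 8 and returning at 9: Suzuki vinylation (CH2=CHBF3K, PdCl2(dppf), Cs2CO3, THF/H2O, 80 °C) gives [2-ethenyl-4-methoxy-6-(methoxymethoxy)phenyl][2,6-bis(methoxymethoxy)-4-methylphenyl]methanone F8. Lemieux–Johnson cleavage (OsO4 cat., NaIO4, 2,6-lutidine, dioxane/H2O) then gives 9.

## Further compounds

F1 | step 15 | methyl 2-[2-(hydroxymethyl)-4-methoxy-6-(methoxymethoxy)phenoxy]-6-(methoxymethoxy)-4-methylbenzoate | COCOc1cc(C)cc(Oc2c(OCOC)cc(OC)cc2CO)c1C(=O)OC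
F2 | step 15 | methyl 2-[2-(bromomethyl)-4-methoxy-6-(methoxymethoxy)phenoxy]-6-(methoxymethoxy)-4-methylbenzoate | COCOc1cc(C)cc(Oc2c(OCOC)cc(OC)cc2CBr)c1C(=O)OC
F3 | step 15 | bromo{[3-methoxy-2-[2-(methoxycarbonyl)-3-(methoxymethoxy)-5-methylphenoxy]-5-(methoxymethoxy)phenyl]methyl}zinc | COCOc1cc(C)cc(Oc2c(OCOC)cc(OC)cc2C[Zn]Br)c1C(=O)OC
F4 | step 15 | methyl 2-[2-(2-{2-[2,6-bis(methoxymethoxy)-4-methylbenzoyl]-5-methoxy-3-(methoxymethoxy)phenyl}-2-hydroxyethyl)-4-methoxy-6-(methoxymethoxy)phenoxy]-6-(methoxymethoxy)-4-methylbenzoate (racemate) | COCOc1cc(C)cc(Oc2c(OCOC)cc(OC)cc2CC(O)c2cc(OC)cc(OCOC)c2C(=O)c2c(OCOC)cc(C)cc2OCOC)c1C(=O)OC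
F5 | step 12 | 3-formyl-2-hydroxy-5-methoxyphenyl 2-bromo-6-(methoxymethoxy)-4-methylbenzoate | COCOc1cc(C)cc(Br)c1C(=O)Oc1cc(OC)cc(C=O)c1O
F6 | step 12 | depsidone (dibenzo[b,e][1,4]dioxepin-11-one) carrying formyl and methoxy on ring B and methoxymethoxy and methyl on ring A | COCOc1cc(C)cc2Oc3c(C=O)cc(OC)cc3OC(=O)c12
F7 | step 12 | methyl 2-(2-formyl-6-hydroxy-4-methoxyphenoxy)-6-(methoxymethoxy)-4-methylbenzoate | COCOc1cc(C)cc(Oc2c(O)cc(OC)cc2C=O)c1C(=O)OC
F8 | step 6 | [2-ethenyl-4-methoxy-6-(methoxymethoxy)phenyl][2,6-bis(methoxymethoxy)-4-methylphenyl]methanone | COCOc1cc(OC)cc(C=C)c1C(=O)c1c(OCOC)cc(C)cc1OCOC
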